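**Proposed synthesis of 6-(3-methylbut-2-enyl)-3-[6-(3-methylbut-2-enyl)indol-1-yl]-1H-indole (26)**

Throughout, "prenyl" means 3-methylbut-2-enyl and "tosyl" means 4-methylphenylsulfonyl. Unprimed locants refer to the N–H indole, primed locants to the N-linked indole.

## Analysis of the target

Target 26 is a 3,1'-linked bisindole in which C3 of a 6-prenyl-1H-indole is bonded to N1' of a second indole that carries its own prenyl group at C6'. It has no stereocentre, and both alkenes end in a gem-dimethyl group, so there is no alkene geometry to set and the problem is purely one of constitution. The sensitive groups are the two trisubstituted prenyl alkenes, which suffer from protic acid, electrophiles and metal hydride migration, the free N–H indole with an open C2, and the second indole with open C2' and C3'. The C3–N1' link is formally that of a 3-aminoindole, whose parent amine oxidises easily. The synthesis is hard for two reasons: the bond between indole C3 and an indole nitrogen cannot be made reliably from a 3-haloindole and an indole N–H, and the prenyl groups sit at C6 and C6', positions that electrophilic substitution does not reach. The strategy rests on the benzo ring of the N-linked indole (C3a', C4', C5', C6', C7', C7a'), which carries hydrogen at C4', C5' and C7' and carbon only at C6'. If that ring is built last, the N-linked unit is at first only a pyrrole, which can be made from a primary amine, and a succinate annulation of its 2-carbaldehyde then puts the ester carbon exactly at C6', the future benzylic carbon of the prenyl group, leaving at C4' an oxygen that has to be removed.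

## Retrosynthetic reasoning

**26 to 25.** Only the N1–S bond is cut. The sulfonyl group stays to the very end because it deactivates C2 and C3 of the first indole in every earlier step, and it can be removed reductively without acid, so the two prenyl groups are not endangered.

**25 to 23 and 24.** The C6' prenyl group is cut between its benzylic CH2 and its vinylic CH. This is where the annulation leaves its carbon, so only the four-carbon alkenyl unit of boronate 24 has to be added. Because 24 brings the double bond ready-made, the coupling has no linear/branched ambiguity.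

**23 back to 18.** Chloride 23 comes from alcohol 21 through sulfonate 22, alcohol 21 from triflate 20 by replacing C–O with C–H, triflate 20 from phenol 19, and 19 from acetate ester 18 by one hydride reduction that cleaves the C4' acetate and reduces the C6' ester together. These are functional-group changes only. They remove the C4' oxygen, which is the price of the annulation, at a stage where the only other C–O bond is a primary alcohol that does not interfere.

**18 to 13.** This is the central disconnection: the C3a'–C4' bond is cut and the benzo ring opens to acid 13, a pyrrole bearing a four-carbon acid side chain at its C2. It is cut here and not at a C–N bond because the precursor then needs nothing more than an aldehyde on a pyrrole, and because the ring closes onto the electron-rich pyrrole C3 with no regiochemical choice. The forward reaction has to turn the acid of 13 into ketene 15, close the ring and aromatise it.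

**13 to 10 and 11.** The C7'=C6' double bond is cut in the aldol sense to aldehyde 10 and succinate 11. The forward condensation must give the E acid, in which the pyrrole and the CH2CO2H arm are cis, since only that isomer can cyclise.

**10 to 8.** The formyl C–C bond at pyrrole C2 is cut. The two α-positions of the pyrrole in 8 are equivalent, and the sulfonylated indole does not compete for the electrophile.

**8 to 6 and 7.** The C6–CH2 bond of the first prenyl group is cut to aryl bromide 6 and boronate 7. The prenyl group is introduced only at this stage, so the alkene never meets the nitrating agent, the reducing metal or the hot carboxylic acid of the earlier steps.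

**6 to 3 and 4.** Both N–C bonds of the pyrrole ring are cut, leading back to amine 5, formed in the flask from nitro compound 3, and the four-carbon dialdehyde equivalent 4. The C3–N1' bond of the target is thus never made by a coupling; it is the C–N bond of a nitro group.

**3 to 2 to 1.** The C3–N bond comes from electrophilic nitration of sulfonamide 2, and 2 from N-sulfonylation of 6-bromoindole 1, whose bromine marks C6 for the later prenylation.

## Alternatives that were turned down

Alternative 1: The cut is at C3–N1' and N1'–C2', so the pyrrole ring of the N-linked indole is formed last from two halves, the indoxyl 1-acetyl-6-prenylindolin-3-one A1 and 2-ethynyl-5-prenylaniline A2. In the forward step NaAuCl4, a salt of trivalent gold, is to promote condensation of the aniline nitrogen of A2 with the C3 ketone of A1 and then 5-endo hydroamination of the alkyne, which gives 1-acetyl-6-prenyl-3-(6-prenylindol-1-yl)indole A3, one deacylation away from 26. In its favour, the plan is convergent, both prenyl groups are in place before the union and nothing has to be excised afterwards; in step count and convergency it is clearly stronger than the chosen linear route. Against it, each half needs its own regiodefined prenylation, A1 is an enolisable ketone of modest electrophilicity and A2 is a weak nucleophile. The carbophilic catalyst can also close A2 on its own to 6-prenyl-1H-indole A4, and A4 is a dead end because it no longer has a primary amine to condense with A1. The catalyst moreover works next to two nucleophilic prenyl alkenes and a terminal alkyne. Compared with this, the chosen route gives up convergency; in return its C3–N bond comes from a primary amine and a dialdehyde equivalent with no metal near the alkenes, and every bond-forming step has a close analogue.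

Alternative 2: The cut is at C3–C3a and N1–C7a of the N–H indole, whose pyrrole ring is built last on a carbocycle. The partners are 4-(6-prenylindol-1-yl)-1-tosyl-1,2,3-triazole A5 and the Birch-type diene 1-methoxy-5-prenylcyclohexa-1,4-diene A6. Rh2(OAc)4 is to denitrogenate A5 to an azavinyl carbene, which adds to the enol ether bond of A6; ring closure through nitrogen and loss of the methoxy group give 6-prenyl-3-(6-prenylindol-1-yl)-1-tosyl-4,7-dihydroindole A7, which still needs dehydrogenation and desulfonylation. In its favour, transannulation of N-sulfonyltriazoles with enol ethers is a known pyrrole synthesis, the sulfonyl group arrives on the right nitrogen, the Birch pattern fixes the prenyl group at C6, A7 should aromatise easily, and the sequence would be shorter than the chosen one. Against it, A5 is a triazole with nitrogen at C4; it can only be assembled by azide–alkyne cycloaddition on an alkyne that carries the indole nitrogen directly, and with such nitrogen-substituted alkynes the metallated triazole tends to fragment to a ketenimine. A6 offers three alkenes, besides the prenyl group on A5, to an electrophilic carbene, and its skipped diene can slip into conjugation. Compared with this, the chosen route is longer, but it places the indolyl substituent on a stable pyrrole and not on a carbene precursor of doubtful stability.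

Alternative 3: The cut is at C3a'–C7a' and C4'–C5', so the benzo ring and the five-membered ring of the N-linked unit both come from N-(but-3-ynyl)-N-(6-prenyl-1-tosylindol-3-yl)-5-prenylpyridazin-3-amine A8. On heating, the alkyne of A8 is to add across pyridazine C3 and C6 in an intramolecular inverse-demand cycloaddition, and cycloreversion with denitrogenation then gives 6-prenyl-1-(6-prenyl-1-tosylindol-3-yl)indoline A9, which needs dehydrogenation and desulfonylation. In its favour, one catalyst-free step closes two rings, the prenyl group is already at C6' and no oxygen or ester is left to convert; on economy after the key step it is stronger than the chosen route, which spends six steps there. Against it, an amino-substituted pyridazine is an electron-rich azadiene and the alkyne is unactivated, so temperatures well above those of the chosen cyclisation are to be expected, at which the prenyl groups can enter ene reactions. A8 also requires two successive N-functionalisations of a fragile 3-aminoindole, one of them with a homopropargyl electrophile prone to elimination, and the final dehydrogenation of A9 has to spare two benzylic-allylic CH2 groups. Compared with this, the chosen route uses the same amine only in a one-pot double condensation and cyclises in a buffered medium at moderate temperature.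

Key step: step 7

Remark on the chemistry: acid 13 is taken as the E isomer, the one a Stobbe condensation of an aromatic aldehyde is expected to favour and the only one that can cyclise.

## Route

Step 1
Reactants: 1 6-bromo-1H-indole
Product: 2 6-bromo-1-tosylindole
Conditions: TsCl, 50% aq NaOH, Bu4NHSO4 (cat.), toluene, rt
Reagents that add atoms: p-toluenesulfonyl chloride, Cc1ccc(cc1)S(=O)(=O)Cl
Why: Phase-transfer N-sulfonylation of the indole anion; the tosyl group limits the later nitration to C3, stabilises the 3-amino stage and blocks N1 until the end.

Step 2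
Reactants: 2 6-bromo-1-tosylindole
Product: 3 6-bromo-3-nitro-1-tosylindole
Conditions: fuming HNO3, Ac2O, −60 °C → rt
Reagents that add atoms: nitric acid, O[N+](=O)[O-], delivered as acetyl nitrate, CC(=O)O[N+](=O)[O-]
Why: Electrophilic nitration of an N-sulfonylindole with acetyl nitrate goes to C3, the enamine carbon; the brominated benzo ring is deactivated and no alkene is present yet.

Step 3
Reactants: 3 6-bromo-3-nitro-1-tosylindole; 4 2,5-dimethoxytetrahydrofuran
Product: 6 6-bromo-3-(pyrrol-1-yl)-1-tosylindole, via 3-aminoindole 5 (not isolated)
Conditions: Fe powder, AcOH, 90 °C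
Reagents that add atoms: none
Why: Béchamp-type nitro reduction runs in the same acid that unmasks the 1,4-dicarbonyl unit of 4, so the oxidation-prone amine 5 should be trapped by Clauson–Kaas condensation as it forms; the aryl bromide and the sulfonamide are inert to Fe in AcOH.

Step 4
Reactants: 6 6-bromo-3-(pyrrol-1-yl)-1-tosylindole; 7 3-methylbut-2-enylboronic acid pinacol ester
Product: 8 6-prenyl-3-(pyrrol-1-yl)-1-tosylindole
Conditions: Pd(OAc)2 (3 mol %), tBuXPhos (6 mol %), aq K3PO4, THF, 40 °C
Reagents that add atoms: none
Why: Suzuki–Miyaura coupling of an aryl bromide with an allylic boronate on zerovalent palladium; the bulky di-tert-butylbiarylphosphine should let the first-formed tertiary σ-allyl palladium species relax to the primary one before reductive elimination, so the linear prenyl isomer is expected, and nothing in 6 is base-labile at 40 °C.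

Step 5
Reactants: 8 6-prenyl-3-(pyrrol-1-yl)-1-tosylindole
Product: 10 1-(6-prenyl-1-tosylindol-3-yl)pyrrole-2-carbaldehyde, via iminium chloride 9 (not isolated)
Conditions: POCl3, DMF, ClCH2CH2Cl, 0 °C → rt; then aq NaOAc
Reagents that add atoms: N,N-dimethylformamide, CN(C)C=O; water, O
Why: Vilsmeier–Haack formylation; an N-arylpyrrole reacts at its α-position far faster than a sulfonylated indole or an isolated alkene, the two α-positions are equivalent, and excess DMF buffers the HCl set free.

Step 6
Reactants: 10 1-(6-prenyl-1-tosylindol-3-yl)pyrrole-2-carbaldehyde; 11 diethyl succinate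
Product: 13 (E)-3-ethoxycarbonyl-4-[1-(6-prenyl-1-tosylindol-3-yl)pyrrol-2-yl]but-3-enoic acid, via paraconic ester lactone 12 (not isolated)
Conditions: KOtBu, tBuOH/THF, 0 → 45 °C; then cold 1 M HCl
Reagents that add atoms: none
Why: Stobbe condensation: the succinate enolate adds to the aldehyde, the alkoxide lactonises to 12, and base-induced ring opening gives the carboxylate irreversibly; elimination should place the pyrrole trans to the ester, that is the E acid with pyrrole and CH2CO2H cis, and the hindered alkoxide is a poor nucleophile at the sulfonyl sulfur.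

Step 7
Reactants: 13 (E)-3-ethoxycarbonyl-4-[1-(6-prenyl-1-tosylindol-3-yl)pyrrol-2-yl]but-3-enoic acid
Product: 18 ethyl 4-acetoxy-1-(6-prenyl-1-tosylindol-3-yl)indole-6-carboxylate, via mixed anhydride 14 (not isolated), via dienylketene 15 (not isolated), via bicyclic dienone 16 (not isolated), via 4-hydroxyindole ester 17 (not isolated)
Conditions: Ac2O, NaOAc, 130–140 °C
Reagents that add atoms: acetic anhydride, CC(=O)OC(C)=O
Why: Acetic anhydride turns the acid into mixed anhydride 14, and acetate removes the α-proton so that acetate is expelled and dienylketene 15 forms, conjugated through the ketene C5'=C4' bond, the C6'=C7' bond and the pyrrole C2=C3 bond. A thermal disrotatory six-electron electrocyclisation then joins the ketene carbon (C4') to pyrrole C3 (C3a') in a six-membered closure to dienone 16; enolisation restores the pyrrole as phenol 17, and acetylation to 18 makes the sequence irreversible. The closest known reaction type is the Stobbe half-ester benzannulation in acetic anhydride and acetate, which converts aryl and N-substituted pyrrol-2-yl half-esters into 4-acetoxy-2-naphthoates and 4-acetoxyindole-6-carboxylates. The only stereocentre, C3a' of 16, is transient and is erased on aromatisation, so no stereocontrol is needed. The step needs closure at pyrrole C3: the pyrrole nitrogen is fully substituted, so closure on nitrogen is excluded, and C2 of the sulfonylated indole is electron-poor and cannot be reached in a six-membered transition state. It also needs the ketene arm cis to the pyrrole, which the E geometry of 13 provides, while the bulky N-substituent should favour the rotamer in which the side chain lies over C3. The buffered medium, free of strong acid, should leave the prenyl group and the sulfonamide untouched.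

Step 8
Reactants: 18 ethyl 4-acetoxy-1-(6-prenyl-1-tosylindol-3-yl)indole-6-carboxylate
Product: 19 6-(hydroxymethyl)-1-(6-prenyl-1-tosylindol-3-yl)indol-4-ol
Conditions: i-Bu2AlH (5 equiv), CH2Cl2, −78 → 0 °C; aq KNaC4H4O6 (potassium sodium tartrate)
Reagents that add atoms: none
Why: Hydride reduction of the ethyl ester to the benzylic alcohol and reductive cleavage of the aryl acetate in one operation; the sulfonamide, the alkene and the indole rings are inert to i-Bu2AlH at low temperature.

Step 9
Reactants: 19 6-(hydroxymethyl)-1-(6-prenyl-1-tosylindol-3-yl)indol-4-ol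
Product: 20 6-(hydroxymethyl)-1-(6-prenyl-1-tosylindol-3-yl)indol-4-yl trifluoromethanesulfonate
Conditions: PhNTf2, Et3N, CH2Cl2, 0 °C → rt
Reagents that add atoms: N-phenylbis(trifluoromethanesulfonimide), O=S(=O)(N(c1ccccc1)S(=O)(=O)C(F)(F)F)C(F)(F)F
Why: Chemoselective O-sulfonylation: this mild triflating agent with a tertiary amine reacts with phenoxides but not with primary alcohols, so only the C4' oxygen is activated.

Step 10
Reactants: 20 6-(hydroxymethyl)-1-(6-prenyl-1-tosylindol-3-yl)indol-4-yl trifluoromethanesulfonate
Product: 21 [1-(6-prenyl-1-tosylindol-3-yl)indol-6-yl]methanol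
Conditions: Pd(OAc)2 (5 mol %), dppf, HCO2H, Et3N, DMF, 60 °C
Reagents that add atoms: none
Why: Palladium-catalysed formate reduction of an aryl triflate (oxidative addition, formate exchange, decarboxylation, C–H reductive elimination) removes the C4' oxygen; the isolated trisubstituted alkene and the benzylic alcohol should not react.

Step 11
Reactants: 21 [1-(6-prenyl-1-tosylindol-3-yl)indol-6-yl]methanol
Product: 23 6-(chloromethyl)-1-(6-prenyl-1-tosylindol-3-yl)indole, via benzylic mesylate 22 (not isolated)
Conditions: MsCl, LiCl, 2,4,6-collidine, DMF, 0 °C
Reagents that add atoms: lithium chloride, [Li+].[Cl-]; methanesulfonyl chloride, CS(=O)(=O)Cl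
Why: Mesylation and chloride displacement in one flask under collidine buffering gives the benzylic chloride without free acid; the chloride is preferred to the bromide to limit self-alkylation of the indole.

Step 12
Reactants: 23 6-(chloromethyl)-1-(6-prenyl-1-tosylindol-3-yl)indole; 24 2-methylprop-1-enylboronic acid pinacol ester
Product: 25 6-prenyl-1-(6-prenyl-1-tosylindol-3-yl)indole
Conditions: PdCl2(dppf) (5 mol %), K3PO4, THF/H2O, 65 °C
Reagents that add atoms: none
Why: Suzuki–Miyaura coupling of a benzylic chloride with an alkenylboronate; the benzylpalladium intermediate has no β-hydrogen, and the bond formed is the CH2–CH= bond of the prenyl group, so the position of the double bond is fixed by 24.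

Step 13
Reactants: 25 6-prenyl-1-(6-prenyl-1-tosylindol-3-yl)indole
Product: 26 6-(3-methylbut-2-enyl)-3-[6-(3-methylbut-2-enyl)indol-1-yl]-1H-indole
Conditions: Mg turnings, MeOH, rt, sonication
Reagents that add atoms: none
Why: Electron-transfer cleavage of the N–S bond of an N-sulfonylindole by Mg in MeOH, followed by protonation; isolated alkenes are not reduced, and no sulfonate ester is formed that could alkylate the freed nitrogen.

## Compound list

1 | 6-bromo-1H-indole | Brc1ccc2cc[nH]c2c1 | starting material
2 | 6-bromo-1-tosylindole | Cc1ccc(cc1)S(=O)(=O)n1ccc2ccc(Br)cc21 | intermediate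
3 | 6-bromo-3-nitro-1-tosylindole | Cc1ccc(cc1)S(=O)(=O)n1cc([N+](=O)[O-])c2ccc(Br)cc21 | intermediate
4 | 2,5-dimethoxytetrahydrofuran (cis/trans mixture) | COC1CCC(OC)O1 | starting material
5 | 3-amino-6-bromo-1-tosylindole (not isolated) | Cc1ccc(cc1)S(=O)(=O)n1cc(N)c2ccc(Br)cc21 | intermediate
6 | 6-bromo-3-(pyrrol-1-yl)-1-tosylindole | Cc1ccc(cc1)S(=O)(=O)n1cc(-n2cccc2)c2ccc(Br)cc21 | intermediate
7 | 3-methylbut-2-enylboronic acid pinacol ester | CC(C)=CCB1OC(C)(C)C(C)(C)O1 | starting material
8 | 6-prenyl-3-(pyrrol-1-yl)-1-tosylindole | Cc1ccc(cc1)S(=O)(=O)n1cc(-n2cccc2)c2ccc(CC=C(C)C)cc21 | intermediate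
9 | dimethyl[[1-(6-prenyl-1-tosylindol-3-yl)pyrrol-2-yl]methylidene]ammonium chloride (not isolated) | C[N+](C)=Cc1cccn1-c1cn(S(=O)(=O)c2ccc(C)cc2)c2cc(CC=C(C)C)ccc12.[Cl-] | intermediate
10 | 1-(6-prenyl-1-tosylindol-3-yl)pyrrole-2-carbaldehyde | O=Cc1cccn1-c1cn(S(=O)(=O)c2ccc(C)cc2)c2cc(CC=C(C)C)ccc12 | intermediate
11 | diethyl succinate | CCOC(=O)CCC(=O)OCC | starting material
12 | ethyl 5-oxo-2-[1-(6-prenyl-1-tosylindol-3-yl)pyrrol-2-yl]tetrahydrofuran-3-carboxylate (not isolated; racemic mixture of diastereomers) | CCOC(=O)C1CC(=O)OC1c1cccn1-c1cn(S(=O)(=O)c2ccc(C)cc2)c2cc(CC=C(C)C)ccc12 | intermediate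
13 | (E)-3-ethoxycarbonyl-4-[1-(6-prenyl-1-tosylindol-3-yl)pyrrol-2-yl]but-3-enoic acid | OC(=O)C/C(C(=O)OCC)=C\c1cccn1-c1cn(S(=O)(=O)c2ccc(C)cc2)c2cc(CC=C(C)C)ccc12 | intermediate
14 | acetic (E)-3-ethoxycarbonyl-4-[1-(6-prenyl-1-tosylindol-3-yl)pyrrol-2-yl]but-3-enoic anhydride (not isolated) | CC(=O)OC(=O)C/C(C(=O)OCC)=C\c1cccn1-c1cn(S(=O)(=O)c2ccc(C)cc2)c2cc(CC=C(C)C)ccc12 | intermediate
15 | ethyl (E)-4-oxo-2-[[1-(6-prenyl-1-tosylindol-3-yl)pyrrol-2-yl]methylidene]but-3-enoate, the dienylketene (not isolated) | O=C=C/C(C(=O)OCC)=C\c1cccn1-c1cn(S(=O)(=O)c2ccc(C)cc2)c2cc(CC=C(C)C)ccc12 | intermediate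
16 | ethyl 4-oxo-1-(6-prenyl-1-tosylindol-3-yl)-3a,4-dihydroindole-6-carboxylate (not isolated; racemic at C3a') | CCOC(=O)C1=CC(=O)C2C=CN(c3cn(S(=O)(=O)c4ccc(C)cc4)c4cc(CC=C(C)C)ccc34)C2=C1 | intermediate
17 | ethyl 4-hydroxy-1-(6-prenyl-1-tosylindol-3-yl)indole-6-carboxylate (not isolated) | CCOC(=O)c1cc(O)c2ccn(-c3cn(S(=O)(=O)c4ccc(C)cc4)c4cc(CC=C(C)C)ccc34)c2c1 | intermediate
18 | ethyl 4-acetoxy-1-(6-prenyl-1-tosylindol-3-yl)indole-6-carboxylate | CCOC(=O)c1cc(OC(C)=O)c2ccn(-c3cn(S(=O)(=O)c4ccc(C)cc4)c4cc(CC=C(C)C)ccc34)c2c1 | intermediate
19 | 6-(hydroxymethyl)-1-(6-prenyl-1-tosylindol-3-yl)indol-4-ol | OCc1cc(O)c2ccn(-c3cn(S(=O)(=O)c4ccc(C)cc4)c4cc(CC=C(C)C)ccc34)c2c1 | intermediate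
20 | 6-(hydroxymethyl)-1-(6-prenyl-1-tosylindol-3-yl)indol-4-yl trifluoromethanesulfonate | OCc1cc(OS(=O)(=O)C(F)(F)F)c2ccn(-c3cn(S(=O)(=O)c4ccc(C)cc4)c4cc(CC=C(C)C)ccc34)c2c1 | intermediate
21 | [1-(6-prenyl-1-tosylindol-3-yl)indol-6-yl]methanol | OCc1ccc2ccn(-c3cn(S(=O)(=O)c4ccc(C)cc4)c4cc(CC=C(C)C)ccc34)c2c1 | intermediate
22 | [1-(6-prenyl-1-tosylindol-3-yl)indol-6-yl]methyl methanesulfonate (not isolated) | CS(=O)(=O)OCc1ccc2ccn(-c3cn(S(=O)(=O)c4ccc(C)cc4)c4cc(CC=C(C)C)ccc34)c2c1 | intermediate
23 | 6-(chloromethyl)-1-(6-prenyl-1-tosylindol-3-yl)indole | ClCc1ccc2ccn(-c3cn(S(=O)(=O)c4ccc(C)cc4)c4cc(CC=C(C)C)ccc34)c2c1 | intermediate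
24 | 2-methylprop-1-enylboronic acid pinacol ester | CC(C)=CB1OC(C)(C)C(C)(C)O1 | starting material
25 | 6-prenyl-1-(6-prenyl-1-tosylindol-3-yl)indole | CC(C)=CCc1ccc2ccn(-c3cn(S(=O)(=O)c4ccc(C)cc4)c4cc(CC=C(C)C)ccc34)c2c1 | intermediate
26 | 6-(3-methylbut-2-enyl)-3-[6-(3-methylbut-2-enyl)indol-1-yl]-1H-indole | CC(C)=CCc1ccc2c(-n3ccc4ccc(CC=C(C)C)cc43)c[nH]c2c1 | target

## Step count and least certain steps

Total step count: 13. Longest linear sequence: 13 steps, from 1 to 26.

**Step 7 (key step).** The most likely failure is loss of the ketene to intermolecular acylation and oligomerisation before it cyclises, because the reactive rotamer about the pyrrole–CH= bond has to be populated against the neighbouring N-substituent. Isomerisation of the acrylate away from the E geometry at 130–140 °C would have the same effect. Fallback: setting out from 13, the acid is converted under neutral conditions with 1-chloro-N,N,2-trimethylprop-1-en-1-amine in CH2Cl2 at 0 °C into (E)-3-ethoxycarbonyl-4-[1-(6-prenyl-1-tosylindol-3-yl)pyrrol-2-yl]but-3-enoyl chloride F1. This is allowed to acylate pyrrole C3 in a Friedel–Crafts sense below room temperature, if need be with ZnCl2, in the presence of 2,6-di-tert-butylpyridine, which takes up the hydrogen chloride and so protects the prenyl group. Enolisation gives phenol 17, now isolated, which takes the place of 18 in step 8 and returns to the route at 19.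

**Step 4.** Allyl transfer through the γ-terminus would give the 1,1-dimethylallyl isomer, since transmetalation of an allylic boronate is SE2'-like and the linear outcome depends on ligand-controlled equilibration; protodeboronation is a second drain. Fallback: setting out from 6, coupling with allylboronic acid pinacol ester (PdCl2(dppf), K3PO4, THF/H2O), which has no regiochemical choice, gives 6-allyl-3-(pyrrol-1-yl)-1-tosylindole F2. Cross-metathesis of F2 in 2-methylbut-2-ene with the second-generation Grubbs catalyst RuCl2(=CHPh)(PCy3)(H2IMes) returns to the route at 8.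

**Step 6.** Alkoxide attack at sulfur with loss of the tosyl group is the main risk. A second is slow addition to the aldehyde, which is a vinylogous formamide and therefore a weak electrophile, so that warming is needed and the first risk grows. Fallback: setting out from 10, a Horner–Wadsworth–Emmons reaction with 4-tert-butyl 1-ethyl 2-(diethoxyphosphoryl)butanedioate (NaH, THF, 0 °C → rt) gives 4-tert-butyl 1-ethyl (E)-2-[[1-(6-prenyl-1-tosylindol-3-yl)pyrrol-2-yl]methylidene]butanedioate F3. The tert-butyl ester of F3 is cleaved with TMSOTf and 2,6-lutidine in CH2Cl2 at 0 °C, buffered conditions that spare the prenyl group, and aqueous work-up returns to the route at 13.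

**Step 3.** Oxidative dimerisation or decomposition of the 3-aminoindole before it condenses, and polymerisation of the unmasked dialdehyde in hot acid, would lower the yield of the pyrrole. Fallback: setting out from 1, iodination (I2, KOH, DMF) gives 6-bromo-3-iodo-1H-indole F4, and tosylation as in step 1 gives 6-bromo-3-iodo-1-tosylindole F5. Copper-catalysed N-arylation of pyrrole at the C–I bond of F5, which reacts before the C–Br bond (CuI, trans-N,N'-dimethylcyclohexane-1,2-diamine, K3PO4, toluene, 110 °C), returns to the route at 6 and replaces steps 2 and 3.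

**Step 5.** Addition of the liberated HCl across the prenyl double bond, and some formylation at pyrrole C3, are the likely losses. Fallback: setting out from 6, the same Vilsmeier conditions are applied before any alkene is present, giving by way of [1-(6-bromo-1-tosylindol-3-yl)pyrrol-2-yl]methylidene(dimethyl)ammonium chloride F6 the aldehyde 1-(6-bromo-1-tosylindol-3-yl)pyrrole-2-carbaldehyde F7. Stille coupling of F7 with tributyl(3-methylbut-2-enyl)stannane (Pd(PPh3)4, DMF, 90 °C), a reagent that does not add to the aldehyde as an allylboronate would, returns to the route at 10.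

**Step 12.** Friedel–Crafts self-alkylation of the nucleophilic indole C3' by the benzylic chloride, homocoupling, and migration of the new double bond into conjugation through a palladium hydride are the risks. Fallback: setting out from 23, the polarity is reversed: zinc insertion (Zn dust, LiCl, THF) gives [1-(6-prenyl-1-tosylindol-3-yl)indol-6-yl]methylzinc chloride F8, no longer an electrophile. Negishi coupling of F8 with 1-bromo-2-methylprop-1-ene (Pd(OAc)2, SPhos, THF, rt) returns to the route at 25.

## Further compounds

F1 | step 7 | (E)-3-ethoxycarbonyl-4-[1-(6-prenyl-1-tosylindol-3-yl)pyrrol-2-yl]but-3-enoyl chloride | ClC(=O)C/C(C(=O)OCC)=C\c1cccn1-c1cn(S(=O)(=O)c2ccc(C)cc2)c2cc(CC=C(C)C)ccc12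
F2 | step 4 | 6-allyl-3-(pyrrol-1-yl)-1-tosylindole | C=CCc1ccc2c(-n3cccc3)cn(S(=O)(=O)c3ccc(C)cc3)c2c1
F3 | step 6 | 4-tert-butyl 1-ethyl (E)-2-[[1-(6-prenyl-1-tosylindol-3-yl)pyrrol-2-yl]methylidene]butanedioate | CC(C)(C)OC(=O)C/C(C(=O)OCC)=C\c1cccn1-c1cn(S(=O)(=O)c2ccc(C)cc2)c2cc(CC=C(C)C)ccc12
F4 | step 3 | 6-bromo-3-iodo-1H-indole | Brc1ccc2c(I)c[nH]c2c1
F5 | step 3 | 6-bromo-3-iodo-1-tosylindole | Cc1ccc(cc1)S(=O)(=O)n1cc(I)c2ccc(Br)cc21
F6 | step 5 | [1-(6-bromo-1-tosylindol-3-yl)pyrrol-2-yl]methylidene(dimethyl)ammonium chloride | C[N+](C)=Cc1cccn1-c1cn(S(=O)(=O)c2ccc(C)cc2)c2cc(Br)ccc12.[Cl-]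
F7 | step 5 | 1-(6-bromo-1-tosylindol-3-yl)pyrrole-2-carbaldehyde | O=Cc1cccn1-c1cn(S(=O)(=O)c2ccc(C)cc2)c2cc(Br)ccc12
F8 | step 12 | [1-(6-prenyl-1-tosylindol-3-yl)indol-6-yl]methylzinc chloride | Cl[Zn]Cc1ccc2ccn(-c3cn(S(=O)(=O)c4ccc(C)cc4)c4cc(CC=C(C)C)ccc34)c2c1
A1 | alternative 1 | 1-acetyl-6-prenylindolin-3-one | CC(=O)N1CC(=O)c2ccc(CC=C(C)C)cc21
A2 | alternative 1 | 2-ethynyl-5-prenylaniline | C#Cc1ccc(CC=C(C)C)cc1N
A3 | alternative 1 | 1-acetyl-6-prenyl-3-(6-prenylindol-1-yl)indole | CC(=O)n1cc(-n2ccc3ccc(CC=C(C)C)cc32)c2ccc(CC=C(C)C)cc21
A4 | alternative 1 | 6-prenyl-1H-indole | CC(C)=CCc1ccc2cc[nH]c2c1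
A5 | alternative 2 | 4-(6-prenylindol-1-yl)-1-tosyl-1,2,3-triazole | Cc1ccc(cc1)S(=O)(=O)n1cc(-n2ccc3ccc(CC=C(C)C)cc32)nn1
A6 | alternative 2 | 1-methoxy-5-prenylcyclohexa-1,4-diene | COC1=CCC=C(CC=C(C)C)C1
A7 | alternative 2 | 6-prenyl-3-(6-prenylindol-1-yl)-1-tosyl-4,7-dihydroindole | CC(C)=CCC1=CCc2c(C1)n(S(=O)(=O)c1ccc(C)cc1)cc2-n1ccc2ccc(CC=C(C)C)cc21
A8 | alternative 3 | N-(but-3-ynyl)-N-(6-prenyl-1-tosylindol-3-yl)-5-prenylpyridazin-3-amine | C#CCCN(c1cc(CC=C(C)C)cnn1)c1cn(S(=O)(=O)c2ccc(C)cc2)c2cc(CC=C(C)C)ccc12
A9 | alternative 3 | 6-prenyl-1-(6-prenyl-1-tosylindol-3-yl)indoline | CC(C)=CCc1ccc2c(c1)N(c1cn(S(=O)(=O)c3ccc(C)cc3)c3cc(CC=C(C)C)ccc13)CC2
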